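## Retrosynthetic overview

1. Feature: ring A of the lower flavan-3-ol unit is a pentasubstituted phloroglucinol. Its C8, bonded to upper C4, lies between C8a (O1) and C7 (OH) and is nearly the twin of C6. Ring A is therefore grown around an alkyne already attached to upper C4, so no C8-against-C6 arylation is needed.
2. Key disconnection (Danheiser benzannulation): lower C8–C8a and C6–C7. This leads back to flavan-4-yl siloxyalkyne 16 (C8 and C7–O) and 3-benzyloxy-4-cinnamylcyclobutenone 31 (C8a–O, C6, C5–O, C4a and the C4–C3–C2–ring B chain).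
3. For 16, upper C2 comes from a rhodium-catalysed asymmetric arylation of a chromone and upper C4 from pseudo-axial alkynylation of the flavan-4-yl cation, followed by acetylide oxidation and O-silylation. For 31, a monoalkylketene adds (2+2) to benzyl ethynyl ether.
4. After ring A, the only free phenol (future O1) closes lower ring C on a (1S,2S)-diol with inversion (2,3-trans). Oxidation and hindered-hydride reduction give 2,3-cis, then desilylation and hydrogenolysis follow.
5. Order of rings: upper A/C (chromone) and upper B, cyclobutenone, lower A (step 12), lower C (step 14).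

Key step: step 12

**Remarks on the chemistry**
- Assumption: the (S)-biaryl bisphosphine is taken to deliver the aryl group to the same enone face as (S)-BINAP does with 2-cyclohexenone. That face corresponds to 2S in the flavanone; the antipodal ligand would serve otherwise.
- Upper C2 is set on O-benzylated material, because base-mediated O-benzylation of a natural 4'-hydroxyflavanone would racemise C2 through the ring-opened chalcone.
- O5 is carried as a benzyl ether. A cyclobutenone with hydrogen at C2 needs an unsubstituted oxyacetylene, and the parent siloxyacetylene tends to isomerise to the silylketene, whereas benzyl ethynyl ether comes from routine chemistry. O7 stays a silyl ether and O1 stays the only free phenol.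
- The dihydroxylation uses stoichiometric OsO4, because aqueous K3Fe(CN)6/K2CO3 would oxidise the free, electron-rich phenolate of 36.

## Route

**Step 1**
Reactants: 1 7-hydroxy-4H-chromen-4-one
Product: 2 7-(benzyloxy)-4H-chromen-4-one
Conditions: BnBr, K2CO3, acetone, reflux
Reagents that add atoms: benzyl bromide, BrCc1ccccc1
Why: Williamson etherification of the acidic 7-OH, done while the molecule has no stereocentre so that the base can do no harm.

**Step 2**
Reactants: 2 7-(benzyloxy)-4H-chromen-4-one; 3 4-(benzyloxy)phenylboronic acid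
Product: 4 (2S)-4',7-bis(benzyloxy)flavanone
Conditions: [Rh(OH)(cod)]2 (1.5 mol %), (S)-MeO-F12-BIPHEP (3.3 mol %), 3 (2 equiv), PhMe/H2O, 20 °C
Reagents that add atoms: none
Why: Hayashi–Miyaura asymmetric 1,4-addition of an arylboronic acid to a chromone, in which the (S)-bisphosphine blocks one enone face so that the aryl group should arrive to give 2S, and the base-free medium avoids retro-oxa-Michael racemisation.

**Step 3**
Reactants: 4 (2S)-4',7-bis(benzyloxy)flavanone
Product: 5 (2S,4S)-4',7-bis(benzyloxy)flavan-4-ol (2,4-cis)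
Conditions: NaBH4, THF/MeOH, 0 °C
Reagents that add atoms: none
Why: Borohydride reduction of a flavanone is fast at 0 °C and leaves C2 alone; hydride adds so that the 4-OH ends equatorial and cis to the 2-aryl group (4S), a centre that is erased again in step 5.

**Step 4**
Reactants: 6 ethynyltrimethylsilane
Product: 9 potassium trifluoro[(trimethylsilyl)ethynyl]borate, via lithium (trimethylsilyl)acetylide 7 (not isolated), via lithium alkynyltrimethoxyborate 8 (not isolated)
Conditions: n-BuLi, THF, −78 °C; B(OMe)3, −78 → −20 °C; aq KHF2, → rt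
Reagents that add atoms: trimethyl borate, COB(OC)OC; potassium hydrogen difluoride, [K+].[F-].F
Why: Borylation of a lithium acetylide followed by fluoride exchange with KHF2 is the standard preparation of air-stable potassium alkynyltrifluoroborates.

**Step 5**
Reactants: 5 (2S,4S)-4',7-bis(benzyloxy)flavan-4-ol; 9 potassium trifluoro[(trimethylsilyl)ethynyl]borate
Product: 12 (2S,4R)-4',7-bis(benzyloxy)-4-[(trimethylsilyl)ethynyl]flavan (2,4-trans), via alkynyldifluoroborane 10 (not isolated), via flavan-4-yl cation 11 (not isolated)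
Conditions: 9 (2 equiv), BF3·OEt2 (2 equiv), CH2Cl2/MeCN, −40 → 0 °C
Reagents that add atoms: none
Why: Lewis-acid-promoted SN1 alkynylation of an electron-rich benzylic alcohol with an alkynyltrifluoroborate; cation 11 (stabilised by O1 and 7-OBn) adopts a half-chair with the 2-aryl group equatorial and the slim nucleophile attacks pseudo-axially, the same preference that gives trans-3,5 products from 5-substituted cyclohexenones, so C4 should be set 2,4-trans (4R) and any cis isomer is removed by chromatography.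

**Step 6**
Reactants: 12 (2S,4R)-4',7-bis(benzyloxy)-4-[(trimethylsilyl)ethynyl]flavan
Product: 13 (2S,4S)-4',7-bis(benzyloxy)-4-ethynylflavan (2,4-trans; the descriptor changes by priority only)
Conditions: K2CO3 (0.2 equiv), MeOH/THF, rt
Reagents that add atoms: none
Why: Carbonate-catalysed methanolysis of the C(sp)–SiMe3 bond, too weakly basic to touch the propargylic C4–H.

**Step 7**
Reactants: 13 (2S,4S)-4',7-bis(benzyloxy)-4-ethynylflavan
Product: 16 (2S,4S)-4',7-bis(benzyloxy)-4-[(triisopropylsiloxy)ethynyl]flavan (2,4-trans), via lithium acetylide 14 (not isolated), via lithium ynolate 15 (not isolated)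
Conditions: n-BuLi, THF, −78 °C; LiOOt-Bu (from t-BuOOH + LiN(SiMe3)2), −78 → 0 °C; TIPSOTf, −78 → 0 °C
Reagents that add atoms: tert-butyl hydroperoxide, CC(C)(C)OO; triisopropylsilyl trifluoromethanesulfonate, CC(C)[Si](OS(=O)(=O)C(F)(F)F)(C(C)C)C(C)C
Why: Oxidation of a lithium acetylide with lithium tert-butyl peroxide gives the lithium ynolate, which the bulky silyl triflate captures on oxygen (known acetylide-to-siloxyalkyne sequence), and C4 takes no part.

**Step 8**
Reactants: 17 3,4,5-tris(benzyloxy)benzaldehyde; 18 (3-carboxypropyl)triphenylphosphonium bromide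
Product: 20 (E)-5-[3,4,5-tris(benzyloxy)phenyl]pent-4-enoic acid, via carboxylate ylide 19 (not isolated)
Conditions: 18, NaN(SiMe3)2 (2.2 equiv), THF, 0 °C; 17, −78 °C → rt; then 1 M HCl
Reagents that add atoms: none
Why: Wittig olefination with a carboxylate-bearing ylide, which is E-selective with aromatic aldehydes, and the E acid can be freed of Z isomer by crystallisation.

**Step 9**
Reactants: 21 benzyl alcohol; 22 trichloroethylene
Product: 25 benzyl (E)-1,2-dichlorovinyl ether, via potassium benzyl oxide 23 (not isolated), via dichloroacetylene 24 (not isolated)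
Conditions: KH, THF, 0 °C; 22, −50 °C → rt
Reagents that add atoms: none
Why: The alkoxide dehydrochlorinates trichloroethylene and then adds anti to the dichloroacetylene formed in situ, the usual first half of the dichlorovinyl ether route to alkynyl ethers.

**Step 10**
Reactants: 25 benzyl (E)-1,2-dichlorovinyl ether
Product: 28 benzyl ethynyl ether, via benzyl chloroethynyl ether 26 (not isolated), via lithium (benzyloxy)acetylide 27 (not isolated)
Conditions: n-BuLi (2.2 equiv), Et2O, −78 → −40 °C; MeOH, −78 °C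
Reagents that add atoms: none
Why: Elimination of HCl, chlorine–lithium exchange and cold protonation complete the dichlorovinyl ether route; 28 is kept below room temperature because benzyl alkynyl ethers undergo a (3,3) shift on warming.

**Step 11**
Reactants: 20 (E)-5-[3,4,5-tris(benzyloxy)phenyl]pent-4-enoic acid; 28 benzyl ethynyl ether
Product: 31 (±)-3-(benzyloxy)-4-{(E)-3-[3,4,5-tris(benzyloxy)phenyl]allyl}cyclobut-2-en-1-one, via acid chloride 29 (not isolated), via cinnamylketene 30 (not isolated)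
Conditions: Me2C=C(Cl)NMe2, CH2Cl2, 0 °C; then added slowly to 28 (3 equiv), Et3N, CH2Cl2, 0 °C → rt
Reagents that add atoms: none
Why: HCl-free acid chloride formation spares the electron-rich styrene, amine dehydrochlorination gives the monoalkylketene, and the ketene–ynol ether (2+2) cycloaddition joins the unsubstituted nucleophilic alkyne carbon to the ketene carbonyl carbon, which places H at C2, OBn at C3 and the chain at C4 (racemic, lost in step 12).

**Step 12 (key step)**
Reactants: 16 (2S,4S)-4',7-bis(benzyloxy)-4-[(triisopropylsiloxy)ethynyl]flavan; 31 (±)-3-(benzyloxy)-4-cinnamyl-type cyclobutenone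
Product: 36 2-[(2S,4R)-4',7-bis(benzyloxy)flavan-4-yl]-5-(benzyloxy)-3-(triisopropylsiloxy)-6-{(E)-3-[3,4,5-tris(benzyloxy)phenyl]allyl}phenol, via vinylketene 32 (not isolated), via (2+2) adduct 33 (not isolated), via dienylketene 34 (not isolated), via cyclohexadienone 35 (not isolated)
Conditions: 31 (1.5 equiv), PhMe (0.5 M, degassed, base-washed glass), sealed tube, 110 °C then 135 °C
Reagents that add atoms: none
Why: Heating opens 31 by a four-electron conrotatory electrocyclic reaction, the chain turning outward, to vinylketene 32, and the polarised siloxyalkyne adds (2+2) across its ketene C=C, the flavanyl-bearing nucleophilic carbon (C8) bonding to the ketene carbonyl carbon (C8a) and the oxygenated carbon (C7) to the ketene α-carbon (C6), to give 33. A second four-electron opening leads to dienylketene 34, which closes ring A by a six-electron disrotatory electrocyclisation between C8a and C4a, and dienone 35 tautomerises to phenol 36. This is the Danheiser benzannulation in its siloxyalkyne form, which tolerates α-branched stereodefined alkynes, and the thermal union of 3-alkoxycyclobutenones with alkoxyacetylenes to 3,5-dialkoxyphenols is the closest relative of this pairing. No stereocentre is formed: racemic C4 of 31 becomes aromatic C4a, and upper C2 and C4 are spectators under neutral aprotic heating. The selectivity needed is the orientation of the ketene–alkyne union, fixed by the donor oxygen of the alkyne, so the flavanyl group can only end between the new phenol (future O1) and OTIPS (O7), with the cinnamyl chain ortho to that phenol and OBn at C5. Outward rotation of the chain also keeps the styrene double bond away from the ketene and holds back an intramolecular ketene–alkene addition.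

**Step 13**
Reactants: 36 benzannulation phenol
Product: 38 (1S,2S)-3-{2-(benzyloxy)-5-[(2S,4R)-4',7-bis(benzyloxy)flavan-4-yl]-6-hydroxy-4-(triisopropylsiloxy)phenyl}-1-[3,4,5-tris(benzyloxy)phenyl]propane-1,2-diol, via osmate ester 37 (not isolated)
Conditions: OsO4 (1.1 equiv), (DHQ)2PHAL (1.2 equiv), PhMe, −20 °C; then sat. aq Na2SO3, THF, 40 °C
Reagents that add atoms: osmium tetroxide, O=[Os](=O)(=O)=O
Why: Sharpless asymmetric dihydroxylation run stoichiometrically; (DHQ)2PHAL directs the syn addition to the face of the E-β-alkylstyrene that gives the (1S,2S)-diol, a minor face isomer would be a separable diastereomer, and leaving out K3Fe(CN)6/carbonate spares the free phenol.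

**Step 14**
Reactants: 38 (1S,2S)-diol with free phenol
Product: 42 5,3',4',5'-tetra-O-benzyl-7-O-triisopropylsilyl-(2R,3S)-gallocatechin bearing the (2S,4R)-4',7-bis(benzyloxy)flavan-4-yl group at C8 (2,3-trans), via cyclic orthoformate 39 (not isolated), via dioxolan-2-ylium ion 40 (not isolated), via 3-O-formate 41 (not isolated)
Conditions: HC(OEt)3, PPTS (cat.), ClCH2CH2Cl, rt → 60 °C; then K2CO3 (cat.), MeOH/THF, 0 °C
Reagents that add atoms: none
Why: Orthoester activation of a 1,2-diol; the acid-generated dioxolanylium ion is opened at its benzylic carbon by the only free phenol in a 6-exo-tet closure with inversion (1S → 2R) while C3 keeps S, giving the 2,3-trans flavan-3-ol formate, which brief methanolysis cleaves without touching the aryl silyl ether.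

**Step 15**
Reactants: 42 2,3-trans flavan-3-ol
Product: 43 the corresponding (2R)-flavan-3-one
Conditions: Dess–Martin periodinane, CH2Cl2, 0 °C → rt
Reagents that add atoms: none
Why: Dess–Martin oxidation of a protected flavan-3-ol proceeds under near-neutral conditions that should leave the C2 centre α to the new ketone intact, all phenols being masked.

**Step 16**
Reactants: 43 (2R)-flavan-3-one
Product: 44 5,3',4',5'-tetra-O-benzyl-7-O-triisopropylsilyl-(2R,3R)-epigallocatechin bearing the (2S,4R)-4',7-bis(benzyloxy)flavan-4-yl group at C8 (2,3-cis)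
Conditions: LiBH(s-Bu)3, LiBr, THF, −78 °C
Reagents that add atoms: none
Why: Hindered trialkylborohydride reduction of a flavan-3-one; hydride is delivered to the carbonyl face opposite the 2-aryl group, which places the 3-OH axial and cis to it (3R).

**Step 17**
Reactants: 44 2,3-cis silyl ether
Product: 45 the 7-hydroxy hexabenzyl ether
Conditions: Bu4NF, AcOH, THF, 0 °C
Reagents that add atoms: none
Why: Buffered fluoride cleavage of the aryl silyl ether; with both B rings still benzylated no quinone-methide pathway for C2 epimerisation is open.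

**Step 18**
Reactants: 45 hexabenzyl ether
Product: 46 target, (2S,4R)-4',7-dihydroxyflavan-(4→8)-(2R,3R)-epigallocatechin
Conditions: H2 (1 atm), Pd(OH)2/C, THF/MeOH, rt
Reagents that add atoms: none
Why: Hydrogenolysis of the six benzyl ethers under the mild conditions customary for benzylated proanthocyanidins, which leave the C2–O1 bonds and the C4–C8 bond untouched.

## Compound list

1 | 7-hydroxy-4H-chromen-4-one | O=c1ccoc2cc(O)ccc12 | starting material
2 | 7-(benzyloxy)-4H-chromen-4-one | O=c1ccoc2cc(OCc3ccccc3)ccc12 | intermediate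
3 | 4-(benzyloxy)phenylboronic acid | OB(O)c1ccc(OCc2ccccc2)cc1 | starting material
4 | (2S)-4',7-bis(benzyloxy)flavanone | c1ccccc1COc1ccc([C@@H]2CC(=O)c3ccc(OCc4ccccc4)cc3O2)cc1 | intermediate
5 | (2S,4S)-4',7-bis(benzyloxy)flavan-4-ol | c1ccccc1COc1ccc([C@@H]2C[C@H](O)c3ccc(OCc4ccccc4)cc3O2)cc1 | intermediate
6 | ethynyltrimethylsilane | C#C[Si](C)(C)C | starting material
7 | lithium (trimethylsilyl)acetylide | [Li+].[C-]#C[Si](C)(C)C | intermediate
8 | lithium trimethoxy[(trimethylsilyl)ethynyl]borate | [Li+].CO[B-](OC)(OC)C#C[Si](C)(C)C | intermediate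
9 | potassium trifluoro[(trimethylsilyl)ethynyl]borate | [K+].F[B-](F)(F)C#C[Si](C)(C)C | intermediate
10 | difluoro[(trimethylsilyl)ethynyl]borane | FB(F)C#C[Si](C)(C)C | intermediate
11 | (2S)-4',7-bis(benzyloxy)flavan-4-yl cation | c1ccccc1COc1ccc([C@@H]2C[CH+]c3ccc(OCc4ccccc4)cc3O2)cc1 | intermediate
12 | (2S,4R)-4',7-bis(benzyloxy)-4-[(trimethylsilyl)ethynyl]flavan | c1ccccc1COc1ccc([C@@H]2C[C@@H](C#C[Si](C)(C)C)c3ccc(OCc4ccccc4)cc3O2)cc1 | intermediate
13 | (2S,4S)-4',7-bis(benzyloxy)-4-ethynylflavan | c1ccccc1COc1ccc([C@@H]2C[C@@H](C#C)c3ccc(OCc4ccccc4)cc3O2)cc1 | intermediate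
14 | lithium acetylide of 13 | [Li+].c1ccccc1COc1ccc([C@@H]2C[C@@H](C#[C-])c3ccc(OCc4ccccc4)cc3O2)cc1 | intermediate
15 | lithium ynolate (2,4-trans flavan-4-yl) | [Li+].c1ccccc1COc1ccc([C@@H]2C[C@@H](C#C[O-])c3ccc(OCc4ccccc4)cc3O2)cc1 | intermediate
16 | (2S,4S)-4',7-bis(benzyloxy)-4-[(triisopropylsiloxy)ethynyl]flavan | c1ccccc1COc1ccc([C@@H]2C[C@@H](C#CO[Si](C(C)C)(C(C)C)C(C)C)c3ccc(OCc4ccccc4)cc3O2)cc1 | intermediate
17 | 3,4,5-tris(benzyloxy)benzaldehyde | O=Cc1cc(OCc2ccccc2)c(OCc2ccccc2)c(OCc2ccccc2)c1 | starting material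
18 | (3-carboxypropyl)triphenylphosphonium bromide | [Br-].OC(=O)CCC[P+](c1ccccc1)(c1ccccc1)c1ccccc1 | starting material
19 | sodium 4-(triphenylphosphoranylidene)butanoate | [Na+].[O-]C(=O)CCC=P(c1ccccc1)(c1ccccc1)c1ccccc1 | intermediate
20 | (E)-5-[3,4,5-tris(benzyloxy)phenyl]pent-4-enoic acid | OC(=O)CC/C=C/c1cc(OCc2ccccc2)c(OCc2ccccc2)c(OCc2ccccc2)c1 | intermediate
21 | benzyl alcohol | OCc1ccccc1 | starting material
22 | trichloroethylene | ClC=C(Cl)Cl | starting material
23 | potassium benzyl oxide | [K+].[O-]Cc1ccccc1 | intermediate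
24 | dichloroacetylene | ClC#CCl | intermediate
25 | benzyl (E)-1,2-dichlorovinyl ether | Cl/C=C(\OCc1ccccc1)Cl | intermediate
26 | benzyl chloroethynyl ether | ClC#COCc1ccccc1 | intermediate
27 | lithium (benzyloxy)acetylide | [Li+].[C-]#COCc1ccccc1 | intermediate
28 | benzyl ethynyl ether | C#COCc1ccccc1 | intermediate
29 | (E)-5-[3,4,5-tris(benzyloxy)phenyl]pent-4-enoyl chloride | ClC(=O)CC/C=C/c1cc(OCc2ccccc2)c(OCc2ccccc2)c(OCc2ccccc2)c1 | intermediate
30 | (E)-5-[3,4,5-tris(benzyloxy)phenyl]penta-1,4-dien-1-one (ketene) | O=C=CC/C=C/c1cc(OCc2ccccc2)c(OCc2ccccc2)c(OCc2ccccc2)c1 | intermediate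
31 | (±)-3-(benzyloxy)-4-{(E)-3-[3,4,5-tris(benzyloxy)phenyl]allyl}cyclobut-2-en-1-one | O=C1C=C(OCc2ccccc2)C1C/C=C/c1cc(OCc2ccccc2)c(OCc2ccccc2)c(OCc2ccccc2)c1 | intermediate
32 | 3-benzyloxy vinylketene, chain trans to the ketene carbon | O=C=C/C(OCc1ccccc1)=C/C/C=C/c1cc(OCc2ccccc2)c(OCc2ccccc2)c(OCc2ccccc2)c1 | intermediate
33 | 2-(flavan-4-yl)-3-(triisopropylsiloxy)-4-alkenylcyclobut-2-enone, (2+2) adduct, ring C4 unassigned | c1ccccc1COc1ccc([C@@H]2C[C@@H](C5=C(O[Si](C(C)C)(C(C)C)C(C)C)C(/C(OCc6ccccc6)=C/C/C=C/c6cc(OCc7ccccc7)c(OCc7ccccc7)c(OCc7ccccc7)c6)C5=O)c3ccc(OCc4ccccc4)cc3O2)cc1 | intermediate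
34 | dienylketene | c1ccccc1COc1ccc([C@@H]2C[C@@H](C(=C=O)/C(O[Si](C(C)C)(C(C)C)C(C)C)=C\C(OCc6ccccc6)=C\C/C=C/c6cc(OCc7ccccc7)c(OCc7ccccc7)c(OCc7ccccc7)c6)c3ccc(OCc4ccccc4)cc3O2)cc1 | intermediate
35 | cyclohexa-2,4-dienone, C6 unassigned | c1ccccc1COc1ccc([C@@H]2C[C@@H](C5=C(O[Si](C(C)C)(C(C)C)C(C)C)C=C(OCc6ccccc6)C(C/C=C/c6cc(OCc7ccccc7)c(OCc7ccccc7)c(OCc7ccccc7)c6)C5=O)c3ccc(OCc4ccccc4)cc3O2)cc1 | intermediate
36 | 2-[(2S,4R)-4',7-bis(benzyloxy)flavan-4-yl]-5-(benzyloxy)-3-(triisopropylsiloxy)-6-{(E)-3-[3,4,5-tris(benzyloxy)phenyl]allyl}phenol | c1ccccc1COc1ccc([C@@H]2C[C@@H](c5c(O[Si](C(C)C)(C(C)C)C(C)C)cc(OCc6ccccc6)c(C/C=C/c6cc(OCc7ccccc7)c(OCc7ccccc7)c(OCc7ccccc7)c6)c5O)c3ccc(OCc4ccccc4)cc3O2)cc1 | intermediate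
37 | cyclic osmate ester of 38 (amine ligand omitted) | c1ccccc1COc1ccc([C@@H]2C[C@@H](c5c(O[Si](C(C)C)(C(C)C)C(C)C)cc(OCc6ccccc6)c(C[C@H](O[Os]8(=O)=O)[C@@H](O8)c6cc(OCc7ccccc7)c(OCc7ccccc7)c(OCc7ccccc7)c6)c5O)c3ccc(OCc4ccccc4)cc3O2)cc1 | intermediate
38 | (1S,2S)-diol with free phenol | c1ccccc1COc1ccc([C@@H]2C[C@@H](c5c(O[Si](C(C)C)(C(C)C)C(C)C)cc(OCc6ccccc6)c(C[C@H](O)[C@@H](O)c6cc(OCc7ccccc7)c(OCc7ccccc7)c(OCc7ccccc7)c6)c5O)c3ccc(OCc4ccccc4)cc3O2)cc1 | intermediate
39 | 2-ethoxy-1,3-dioxolane (cyclic orthoformate) of 38, orthoformate carbon unassigned | c1ccccc1COc1ccc([C@@H]2C[C@@H](c5c(O[Si](C(C)C)(C(C)C)C(C)C)cc(OCc6ccccc6)c(C[C@H](OC8OCC)[C@@H](O8)c6cc(OCc7ccccc7)c(OCc7ccccc7)c(OCc7ccccc7)c6)c5O)c3ccc(OCc4ccccc4)cc3O2)cc1 | intermediate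
40 | 1,3-dioxolan-2-ylium ion | c1ccccc1COc1ccc([C@@H]2C[C@@H](c5c(O[Si](C(C)C)(C(C)C)C(C)C)cc(OCc6ccccc6)c(C[C@H](OC8)[C@@H]([O+]=8)c6cc(OCc7ccccc7)c(OCc7ccccc7)c(OCc7ccccc7)c6)c5O)c3ccc(OCc4ccccc4)cc3O2)cc1 | intermediate
41 | 3-O-formate of 42 | c1ccccc1COc1ccc([C@@H]2C[C@@H](c5c(O[Si](C(C)C)(C(C)C)C(C)C)cc(OCc6ccccc6)c6c5O[C@H](c7cc(OCc8ccccc8)c(OCc8ccccc8)c(OCc8ccccc8)c7)[C@@H](OC=O)C6)c3ccc(OCc4ccccc4)cc3O2)cc1 | intermediate
42 | protected dimer, lower unit (2R,3S), 2,3-trans | c1ccccc1COc1ccc([C@@H]2C[C@@H](c5c(O[Si](C(C)C)(C(C)C)C(C)C)cc(OCc6ccccc6)c6c5O[C@H](c7cc(OCc8ccccc8)c(OCc8ccccc8)c(OCc8ccccc8)c7)[C@@H](O)C6)c3ccc(OCc4ccccc4)cc3O2)cc1 | intermediate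
43 | protected dimer, lower unit (2R)-flavan-3-one | c1ccccc1COc1ccc([C@@H]2C[C@@H](c5c(O[Si](C(C)C)(C(C)C)C(C)C)cc(OCc6ccccc6)c6c5O[C@H](c7cc(OCc8ccccc8)c(OCc8ccccc8)c(OCc8ccccc8)c7)C(=O)C6)c3ccc(OCc4ccccc4)cc3O2)cc1 | intermediate
44 | protected dimer, lower unit (2R,3R), 2,3-cis | c1ccccc1COc1ccc([C@@H]2C[C@@H](c5c(O[Si](C(C)C)(C(C)C)C(C)C)cc(OCc6ccccc6)c6c5O[C@H](c7cc(OCc8ccccc8)c(OCc8ccccc8)c(OCc8ccccc8)c7)[C@H](O)C6)c3ccc(OCc4ccccc4)cc3O2)cc1 | intermediate
45 | hexabenzyl ether with free 7-OH (lower unit) | c1ccccc1COc1ccc([C@@H]2C[C@@H](c5c(O)cc(OCc6ccccc6)c6c5O[C@H](c7cc(OCc8ccccc8)c(OCc8ccccc8)c(OCc8ccccc8)c7)[C@H](O)C6)c3ccc(OCc4ccccc4)cc3O2)cc1 | intermediate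
46 | CNP0220331.1, (2S,4R)-4',7-dihydroxyflavan-(4→8)-(2R,3R)-epigallocatechin | Oc1ccc([C@@H]2C[C@@H](c3c(O)cc(O)c4c3O[C@H](c3cc(O)c(O)c(O)c3)[C@H](O)C4)c3ccc(O)cc3O2)cc1 | target

## Step count and risks

Total step count: 18.
Longest linear sequence: 13 steps (1, 2, 3, 5, 6, 7, 12 to 18).

**Step 12.**
- The vinylogous-ester resonance of 31 raises the barrier to its ring opening.
- At the temperature then needed, the siloxyalkyne may drift to a silylketene by silyl shift.
- The crowded secondary substituent slows capture of the vinylketene.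
- The small share of inward-rotated vinylketene may be drained by intramolecular ketene–alkene addition.

The fallback sets out from 5 and returns at 46, and takes ring A ready-made. Commercial (−)-epigallocatechin is benzylated on its five phenols (BnBr, K2CO3, DMF, 0 °C → rt) to 5,7,3',4',5'-penta-O-benzyl-(−)-epigallocatechin F1. Alcohol 5 is ionised with Me3SiOTf in CH2Cl2 at −78 °C in the presence of excess F1. This is the Friedel–Crafts flavanylation customary for proanthocyanidins. Pseudo-axial attack by the more nucleophilic C8 should give the 2,4-trans, 4→8-linked hepta-O-benzyl dimer F2, which is separated from the C6-linked isomer. Hydrogenolysis over Pd(OH)2/C then leads to 46.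

**Step 11.**
- Amine- and ammonium-salt-promoted dimerisation of the monoalkylketene may compete.
- HCl from the ammonium salt may add to the ynol ether.
- The (3,3) shift of 28 may outrun the cycloaddition.

The fallback sets out from 17 and returns at ketene 30, hence at 31. It makes the ketene without base or salt.
- Wittig reaction of 17 with (2-carboxyethyl)triphenylphosphonium bromide and NaN(SiMe3)2 gives (E)-4-[3,4,5-tris(benzyloxy)phenyl]but-3-enoic acid F3.
- Me2C=C(Cl)NMe2 converts it into (E)-4-[3,4,5-tris(benzyloxy)phenyl]but-3-enoyl chloride F4.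
- Excess CH2N2 in Et2O at 0 °C gives (E)-1-diazo-5-[3,4,5-tris(benzyloxy)phenyl]pent-4-en-2-one F5.
- Irradiation of F5 with blue light (about 440 nm, outside the styrene absorption) in the presence of 28 triggers a Wolff rearrangement to 30, which is trapped as 31.

**Step 14.** Attack by the crowded phenol, flanked by the flavanyl group, may be slow. The dioxolanylium ion could then ionise further to an open benzylic cation, which erodes the inversion at C2, or the orthoformate could simply persist. The fallback sets out from 38 and returns at 42. It is a Mitsunobu cyclisation (PPh3, DIAD, THF, 0 °C), a known closure of 1,3-diarylpropane-1,2-diols to 2,3-trans flavan-3-ols. The benzylic alcohol is activated and displaced by the phenol with inversion in one operation, without any cationic intermediate.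

## Further compounds

F1 | step 12 | 5,7,3',4',5'-penta-O-benzyl-(−)-epigallocatechin | c1c(OCc2ccccc2)cc(OCc2ccccc2)c2c1O[C@H](c1cc(OCc3ccccc3)c(OCc3ccccc3)c(OCc3ccccc3)c1)[C@H](O)C2
F2 | step 12 | hepta-O-benzyl (2S,4R)-flavan-(4→8)-(2R,3R)-epigallocatechin | c1ccccc1COc1ccc([C@@H]2C[C@@H](c5c(OCc6ccccc6)cc(OCc6ccccc6)c6c5O[C@H](c7cc(OCc8ccccc8)c(OCc8ccccc8)c(OCc8ccccc8)c7)[C@H](O)C6)c3ccc(OCc4ccccc4)cc3O2)cc1
F3 | step 11 | (E)-4-[3,4,5-tris(benzyloxy)phenyl]but-3-enoic acid | OC(=O)C/C=C/c1cc(OCc2ccccc2)c(OCc2ccccc2)c(OCc2ccccc2)c1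
F4 | step 11 | (E)-4-[3,4,5-tris(benzyloxy)phenyl]but-3-enoyl chloride | ClC(=O)C/C=C/c1cc(OCc2ccccc2)c(OCc2ccccc2)c(OCc2ccccc2)c1
F5 | step 11 | (E)-1-diazo-5-[3,4,5-tris(benzyloxy)phenyl]pent-4-en-2-one | [N-]=[N+]=CC(=O)C/C=C/c1cc(OCc2ccccc2)c(OCc2ccccc2)c(OCc2ccccc2)c1
F0 | step 14 | none | none
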